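## Retrosynthetic overview

- **Feature:** in the tetrahydropyran (O1, C2 aryl, C3 hydroxyl, C4 ring A, C5 methylene, C6 arylethyl), C2–C5 with oxygen on C3 and a carbonyl placeholder on C4 map onto a 1-methoxy-2,3-bis(silyloxy)butadiene, and O1–C6 onto the C=O of a 3-arylpropanal.
- **Ring formation:** the tetrahydropyran is the only ring made; a catalytic asymmetric oxa-[4+2] addition forms C5–C6 and O1–C2 and sets C6.
- **C2–aryl:** axial diarylcuprate addition to the dihydropyranone gives the 2,6-trans relationship; kinetic protonation sets C3.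
- **C4–ring A:** C4–C5 enol triflate, Suzuki–Miyaura coupling with the ring A boronic acid, then C3-hydroxyl-directed hydrogenation sets C4.
- **Chalcone arm:** bromination of ring A, bromine–lithium exchange, acylation with an (E)-cinnamoyl N-methoxy-N-methylamide; all methoxymethyl groups are removed last without Brønsted acid.

Key step: step 6

Assumption: (R)-BINOL is written as the ligand antipode expected to expose the Re face of the aldehyde; if the addition favours the other face, (S)-BINOL is used and nothing else changes.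

## Route

Step 1
Reactants: 1 3-(4-hydroxyphenyl)propan-1-ol
Product: 2 3-[4-(methoxymethoxy)phenyl]propan-1-ol
Conditions: NaH (1.05 equiv), DMF, 0 °C; MOMCl (1.05 equiv), 0 °C → rt
Reagents that add atoms: chloromethyl methyl ether (MOMCl), COCCl
Why: Williamson-type O-alkylation; one equivalent of NaH deprotonates only the phenol, which is far more acidic than the primary alcohol, so the methoxymethyl group should go on the aryl oxygen.

Step 2
Reactants: 2 3-[4-(methoxymethoxy)phenyl]propan-1-ol
Product: 3 3-[4-(methoxymethoxy)phenyl]propanal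
Conditions: TEMPO (10 mol %), PhI(OAc)2 (1.1 equiv), CH2Cl2, rt
Reagents that add atoms: none
Why: TEMPO-catalysed alcohol oxidation with PhI(OAc)2 as terminal oxidant stops at the aldehyde and leaves the acetal-type protecting group untouched.

Step 3
Reactants: 4 (E)-4-methoxybut-3-en-2-one
Product: 6 3-hydroxy-4,4-dimethoxybutan-2-one (racemic), via epoxide 5 (not isolated)
Conditions: DMDO (acetone solution, 1.1 equiv), CH2Cl2, 0 °C; then MeOH, PPTS (cat.), 0 °C → rt
Reagents that add atoms: dimethyldioxirane (DMDO), CC1(C)OO1; methanol, CO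
Why: Rubottom-type α-hydroxylation: the dioxirane epoxidises the push–pull enol-ether double bond and methanol opens the 2-methoxyoxirane at its acetal carbon; the new carbinol centre is racemic and is erased in step 5.

Step 4
Reactants: 6 3-hydroxy-4,4-dimethoxybutan-2-one
Product: 7 3-[(tert-butyldimethylsilyl)oxy]-4,4-dimethoxybutan-2-one (racemic)
Conditions: TBSCl (1.2 equiv), imidazole (2.5 equiv), DMF, rt
Reagents that add atoms: tert-butyldimethylsilyl chloride (TBSCl), CC(C)(C)[Si](C)(C)Cl
Why: imidazole-promoted silylation of a secondary alcohol; the near-neutral conditions avoid β-elimination of methanol from the β-keto acetal.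

Step 5
Reactants: 7 3-[(tert-butyldimethylsilyl)oxy]-4,4-dimethoxybutan-2-one
Product: 9 (1Z)-2-[(tert-butyldimethylsilyl)oxy]-1-methoxy-3-[(trimethylsilyl)oxy]buta-1,3-diene, via silyl enol ether 8 (not isolated)
Conditions: Et3N (4 equiv), TMSOTf (2.3 equiv), Et2O, 0 °C → rt; pentane extraction, used at once
Reagents that add atoms: trimethylsilyl trifluoromethanesulfonate (TMSOTf), C[Si](C)(C)OS(=O)(=O)C(F)(F)F
Why: soft enolisation and O-silylation of the methyl ketone on its CH3 side gives 8, and a second equivalent of TMSOTf ionises the dimethyl acetal to an oxocarbenium ion that loses the doubly activated C–H proton (acetal-to-enol-ether elimination), so the dioxygenated diene should form with the methoxy group anti to the diene backbone as the main isomer.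

Step 6
Reactants: 3 3-[4-(methoxymethoxy)phenyl]propanal, 9 (1Z)-2-[(tert-butyldimethylsilyl)oxy]-1-methoxy-3-[(trimethylsilyl)oxy]buta-1,3-diene
Product: 11 (2S)-5-[(tert-butyldimethylsilyl)oxy]-2-{2-[4-(methoxymethoxy)phenyl]ethyl}-2,3-dihydro-4H-pyran-4-one, via aldol adduct 10 (not isolated)
Conditions: (R)-BINOL (20 mol %), Ti(Oi-Pr)4 (10 mol %), 4 Å MS, Et2O, −20 °C; then TFA (5 mol %), CH2Cl2, 0 °C
Reagents that add atoms: none
Why: The BINOL–titanium complex binds the aldehyde, and the unsubstituted CH2 terminus of diene 9 (the carbon of the trimethylsilyl enol ether, the most nucleophilic position) attacks the carbonyl carbon in a Mukaiyama aldol addition to give 10, the stepwise counterpart of an oxa-[4+2] cycloaddition, which forms C5–C6. With a trace of TFA the C6 oxygen adds to the methoxy-bearing enol-ether carbon (6-endo-trig oxa-conjugate addition) and methanol is expelled, which forms O1–C2 and closes the pyranone ring; the labile trimethylsilyl group is lost while the tert-butyldimethylsilyl group stays on the C3 oxygen as an enol ether conjugated to the ketone. The closest known reaction is the chiral-Lewis-acid-catalysed hetero-Diels–Alder reaction of 1-methoxy-3-silyloxybutadienes with unbranched aldehydes, including 2-oxygenated dienes used for hexose-type dihydropyranones. The only new stereocentre, C6, is set by the ligand, which shields one face of the bound aldehyde so that attack on the Re face should give the S configuration. The step needs enantioselectivity, which comes from the catalyst, and regioselectivity, which comes from the polarisation of the diene (nucleophilic CH2 terminus, acetal-type methoxy terminus); the geometry of the methoxy-bearing double bond does not matter because that carbon loses its methoxy group.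

Step 7
Reactants: 12 4-bromophenol
Product: 13 1-bromo-4-(methoxymethoxy)benzene
Conditions: NaH (1.1 equiv), DMF, 0 °C; MOMCl (1.1 equiv), 0 °C → rt
Reagents that add atoms: chloromethyl methyl ether (MOMCl), COCCl
Why: Williamson-type O-alkylation of the phenoxide.

Step 8
Reactants: 11 (2S)-5-[(tert-butyldimethylsilyl)oxy]-2-{2-[4-(methoxymethoxy)phenyl]ethyl}-2,3-dihydro-4H-pyran-4-one, 13 1-bromo-4-(methoxymethoxy)benzene
Product: 17 (2S,3R,6S)-3-[(tert-butyldimethylsilyl)oxy]-2-[4-(methoxymethoxy)phenyl]-6-{2-[4-(methoxymethoxy)phenyl]ethyl}oxan-4-one (2-aryl trans to the 6-chain; 3-silyloxy cis to the 2-aryl), via Grignard reagent 14 (not isolated), via magnesium diarylcuprate 15 (not isolated), via silyl enol ether 16 (not isolated)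
Conditions: 13, Mg, THF, rt; CuBr·SMe2 (0.5 equiv per ArMgBr), −40 °C; then 11, Me3SiCl, −78 → −40 °C; then AcOH, THF/H2O, −40 → 0 °C
Reagents that add atoms: none
Why: conjugate addition of a diarylcuprate to the vinylogous ester, accelerated by Me3SiCl: the aryl group should enter C2 axially through a chair-like transition state, anti to the equatorial C6 chain (2,6-trans), and C-protonation of silyl enol ether 16 on the face opposite the pseudoaxial aryl group should place the C3 silyloxy group cis to it under kinetic control.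

Step 9
Reactants: 17 (2S,3R,6S)-3-[(tert-butyldimethylsilyl)oxy]-2-[4-(methoxymethoxy)phenyl]-6-{2-[4-(methoxymethoxy)phenyl]ethyl}oxan-4-one
Product: 19 (2S,3R,6S)-3-[(tert-butyldimethylsilyl)oxy]-2-[4-(methoxymethoxy)phenyl]-6-{2-[4-(methoxymethoxy)phenyl]ethyl}-3,6-dihydro-2H-pyran-4-yl trifluoromethanesulfonate, via potassium enolate 18 (not isolated)
Conditions: KN(SiMe3)2 (1.1 equiv), THF, −78 °C; then 2-[N,N-bis(trifluoromethylsulfonyl)amino]-5-chloropyridine (1.2 equiv), −78 °C
Reagents that add atoms: 2-[N,N-bis(trifluoromethylsulfonyl)amino]-5-chloropyridine, FC(F)(F)S(=O)(=O)N(c1ccc(Cl)cn1)S(=O)(=O)C(F)(F)F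
Why: kinetic enolisation with the hindered amide base should occur at the C5 methylene and not at the silyloxy-bearing C3, and O-sulfonylation of the enolate gives the C4–C5 enol triflate; the low temperature keeps the C3 centre and the β-alkoxy ketone (retro-oxa-Michael opening) intact.

Step 10
Reactants: 20 5-methoxybenzene-1,3-diol
Product: 21 1-methoxy-3,5-bis(methoxymethoxy)benzene
Conditions: NaH (2.3 equiv), DMF, 0 °C; MOMCl (2.3 equiv), 0 °C → rt
Reagents that add atoms: chloromethyl methyl ether (MOMCl), COCCl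
Why: Williamson-type O-alkylation of both phenoxides.

Step 11
Reactants: 21 1-methoxy-3,5-bis(methoxymethoxy)benzene
Product: 23 [4-methoxy-2,6-bis(methoxymethoxy)phenyl]boronic acid, via aryllithium 22 (not isolated)
Conditions: n-BuLi (1.1 equiv), THF, 0 °C; B(Oi-Pr)3 (1.5 equiv), −78 °C → rt; sat. aq. NH4Cl
Reagents that add atoms: triisopropyl borate, CC(C)OB(OC(C)C)OC(C)C; water, O
Why: directed ortho-metalation: the position between the two methoxymethoxy groups is doubly coordinated and should be lithiated in preference to the positions next to the methoxy group; borate trapping and mild hydrolysis give the boronic acid.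

Step 12
Reactants: 19 (2S,3R,6S)-3-[(tert-butyldimethylsilyl)oxy]-2-[4-(methoxymethoxy)phenyl]-6-{2-[4-(methoxymethoxy)phenyl]ethyl}-3,6-dihydro-2H-pyran-4-yl trifluoromethanesulfonate, 23 [4-methoxy-2,6-bis(methoxymethoxy)phenyl]boronic acid
Product: 24 tert-butyl{[(2S,3S,6S)-4-[4-methoxy-2,6-bis(methoxymethoxy)phenyl]-2-[4-(methoxymethoxy)phenyl]-6-{2-[4-(methoxymethoxy)phenyl]ethyl}-3,6-dihydro-2H-pyran-3-yl]oxy}dimethylsilane
Conditions: Pd(OAc)2 (5 mol %), SPhos (10 mol %), K3PO4 (3 equiv), 23 (2 equiv), THF/H2O (10:1), 40 °C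
Reagents that add atoms: none
Why: Suzuki–Miyaura coupling of an enol triflate with a di-ortho-substituted arylboronic acid; the bulky electron-rich biarylphosphine allows transmetalation and reductive elimination at low temperature, which limits protodeboronation, and no stereocentre is touched.

Step 13
Reactants: 24 tert-butyl{[(2S,3S,6S)-4-[4-methoxy-2,6-bis(methoxymethoxy)phenyl]-2-[4-(methoxymethoxy)phenyl]-6-{2-[4-(methoxymethoxy)phenyl]ethyl}-3,6-dihydro-2H-pyran-3-yl]oxy}dimethylsilane
Product: 25 (2S,3S,6S)-4-[4-methoxy-2,6-bis(methoxymethoxy)phenyl]-2-[4-(methoxymethoxy)phenyl]-6-{2-[4-(methoxymethoxy)phenyl]ethyl}-3,6-dihydro-2H-pyran-3-ol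
Conditions: Bu4NF (1.5 equiv), THF, 0 °C → rt
Reagents that add atoms: none
Why: fluoride-mediated desilylation cleaves the only silyl ether; aryl methoxymethyl ethers are inert to fluoride.

Step 14
Reactants: 25 (2S,3S,6S)-4-[4-methoxy-2,6-bis(methoxymethoxy)phenyl]-2-[4-(methoxymethoxy)phenyl]-6-{2-[4-(methoxymethoxy)phenyl]ethyl}-3,6-dihydro-2H-pyran-3-ol
Product: 26 (2S,3S,4S,6S)-4-[4-methoxy-2,6-bis(methoxymethoxy)phenyl]-2-[4-(methoxymethoxy)phenyl]-6-{2-[4-(methoxymethoxy)phenyl]ethyl}oxan-3-ol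
Conditions: H2 (1 atm, up to 10 bar if slow), [Ir(cod)(PCy3)(py)]PF6 (10 mol %), CH2Cl2, rt
Reagents that add atoms: none
Why: hydroxyl-directed homogeneous hydrogenation: the cationic iridium catalyst binds the C3 hydroxyl (held pseudoaxial by allylic strain with ring A) and should deliver both hydrogens to the alkene face syn to it, so ring A ends trans to the C3 hydroxyl and cis to the C6 chain (4S).

Step 15
Reactants: 26 (2S,3S,4S,6S)-4-[4-methoxy-2,6-bis(methoxymethoxy)phenyl]-2-[4-(methoxymethoxy)phenyl]-6-{2-[4-(methoxymethoxy)phenyl]ethyl}oxan-3-ol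
Product: 27 (2S,3S,4S,6S)-4-[3-bromo-4-methoxy-2,6-bis(methoxymethoxy)phenyl]-2-[4-(methoxymethoxy)phenyl]-6-{2-[4-(methoxymethoxy)phenyl]ethyl}oxan-3-ol
Conditions: NBS (1.0 equiv), CH2Cl2, −40 → 0 °C, dark
Reagents that add atoms: N-bromosuccinimide (NBS), O=C1CCC(=O)N1Br
Why: electrophilic aromatic bromination: the trioxygenated ring A is far more nucleophilic than the two mono-oxygenated rings and its two free positions are equivalent, so one equivalent of NBS at low temperature should give the monobromide.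

Step 16
Reactants: 28 4-hydroxybenzaldehyde
Product: 29 4-(methoxymethoxy)benzaldehyde
Conditions: NaH (1.1 equiv), DMF, 0 °C; MOMCl (1.1 equiv), 0 °C → rt
Reagents that add atoms: chloromethyl methyl ether (MOMCl), COCCl
Why: Williamson-type O-alkylation of the phenoxide.

Step 17
Reactants: 29 4-(methoxymethoxy)benzaldehyde, 30 diethyl {2-[methoxy(methyl)amino]-2-oxoethyl}phosphonate
Product: 31 (2E)-N-methoxy-3-[4-(methoxymethoxy)phenyl]-N-methylprop-2-enamide
Conditions: NaH (1.1 equiv), THF, 0 °C → rt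
Reagents that add atoms: none
Why: Horner–Wadsworth–Emmons olefination with a stabilised phosphonate anion should give the (E)-alkene.

Step 18
Reactants: 27 (2S,3S,4S,6S)-4-[3-bromo-4-methoxy-2,6-bis(methoxymethoxy)phenyl]-2-[4-(methoxymethoxy)phenyl]-6-{2-[4-(methoxymethoxy)phenyl]ethyl}oxan-3-ol, 31 (2E)-N-methoxy-3-[4-(methoxymethoxy)phenyl]-N-methylprop-2-enamide
Product: 33 (2E)-1-{3-[(2S,3S,4S,6S)-3-hydroxy-2-[4-(methoxymethoxy)phenyl]-6-{2-[4-(methoxymethoxy)phenyl]ethyl}oxan-4-yl]-6-methoxy-2,4-bis(methoxymethoxy)phenyl}-3-[4-(methoxymethoxy)phenyl]prop-2-en-1-one, via dilithio species 32 (not isolated)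
Conditions: n-BuLi (2.2 equiv), THF, −78 °C; then 31 (1.5 equiv), −78 → −20 °C; sat. aq. NH4Cl
Reagents that add atoms: none
Why: bromine–lithium exchange (with deprotonation of the C3 hydroxyl) is faster than ortho-lithiation of the other rings, and acylation of the aryllithium by the N-methoxy-N-methylamide should stop at the ketone because the chelated adduct breaks down only on work-up; an aryllithium adds 1,2, so the (E)-enone is transferred intact.

Step 19
Reactants: 33 (2E)-1-{3-[(2S,3S,4S,6S)-3-hydroxy-2-[4-(methoxymethoxy)phenyl]-6-{2-[4-(methoxymethoxy)phenyl]ethyl}oxan-4-yl]-6-methoxy-2,4-bis(methoxymethoxy)phenyl}-3-[4-(methoxymethoxy)phenyl]prop-2-en-1-one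
Product: 35 (2E)-1-{2,4-dihydroxy-3-[(2S,3S,4S,6S)-3-hydroxy-2-(4-hydroxyphenyl)-6-[2-(4-hydroxyphenyl)ethyl]oxan-4-yl]-6-methoxyphenyl}-3-(4-hydroxyphenyl)prop-2-en-1-one (CNP0310862.1), via hexakis(trimethylsilyl) ether 34 (not isolated)
Conditions: TMSOTf (12 equiv), 2,2′-bipyridyl (18 equiv), MeCN, 0 °C → rt; then H2O/THF, rt
Reagents that add atoms: none
Why: buffered Lewis-acid acetal cleavage: the TMSOTf/2,2′-bipyridyl pair turns each aryl methoxymethyl ether into an aryl trimethylsilyl ether without free Brønsted acid and water then hydrolyses all silyl ethers, which should spare the C2 benzylic ether (prone to ionisation and epimerisation to the 2,6-cis isomer) and the 2′-hydroxychalcone (prone to flavanone closure).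

## Compound list

1 | 3-(4-hydroxyphenyl)propan-1-ol | OCCCc1ccc(O)cc1 | starting material
2 | 3-[4-(methoxymethoxy)phenyl]propan-1-ol | COCOc1ccc(CCCO)cc1 | intermediate
3 | 3-[4-(methoxymethoxy)phenyl]propanal | COCOc1ccc(CCC=O)cc1 | intermediate
4 | (E)-4-methoxybut-3-en-2-one | CO/C=C/C(C)=O | starting material
5 | trans-1-(3-methoxyoxiran-2-yl)ethan-1-one (racemic, one enantiomer drawn) | CO[C@@H]1O[C@H]1C(C)=O | intermediate
6 | 3-hydroxy-4,4-dimethoxybutan-2-one (racemic) | CC(=O)C(O)C(OC)OC | intermediate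
7 | 3-[(tert-butyldimethylsilyl)oxy]-4,4-dimethoxybutan-2-one (racemic) | CC(=O)C(O[Si](C)(C)C(C)(C)C)C(OC)OC | intermediate
8 | 3-[(tert-butyldimethylsilyl)oxy]-4,4-dimethoxy-2-[(trimethylsilyl)oxy]but-1-ene (racemic) | C=C(O[Si](C)(C)C)C(O[Si](C)(C)C(C)(C)C)C(OC)OC | intermediate
9 | (1Z)-2-[(tert-butyldimethylsilyl)oxy]-1-methoxy-3-[(trimethylsilyl)oxy]buta-1,3-diene | CO/C=C(\O[Si](C)(C)C(C)(C)C)C(=C)O[Si](C)(C)C | intermediate
10 | (1Z,5S)-2-[(tert-butyldimethylsilyl)oxy]-1-methoxy-7-[4-(methoxymethoxy)phenyl]-5-[(trimethylsilyl)oxy]hept-1-en-3-one | CO/C=C(\O[Si](C)(C)C(C)(C)C)C(=O)C[C@H](CCc1ccc(OCOC)cc1)O[Si](C)(C)C | intermediate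
11 | (2S)-5-[(tert-butyldimethylsilyl)oxy]-2-{2-[4-(methoxymethoxy)phenyl]ethyl}-2,3-dihydro-4H-pyran-4-one | O=C1C[C@H](CCc2ccc(OCOC)cc2)OC=C1O[Si](C)(C)C(C)(C)C | intermediate
12 | 4-bromophenol | Oc1ccc(Br)cc1 | starting material
13 | 1-bromo-4-(methoxymethoxy)benzene | COCOc1ccc(Br)cc1 | intermediate
14 | [4-(methoxymethoxy)phenyl]magnesium bromide | COCOc1ccc([Mg]Br)cc1 | intermediate
15 | bromomagnesium bis[4-(methoxymethoxy)phenyl]cuprate | COCOc1ccc([Cu-]c2ccc(OCOC)cc2)cc1.[Mg+]Br | intermediate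
16 | (2S,6S)-3-[(tert-butyldimethylsilyl)oxy]-2-[4-(methoxymethoxy)phenyl]-6-{2-[4-(methoxymethoxy)phenyl]ethyl}-4-[(trimethylsilyl)oxy]-5,6-dihydro-2H-pyran | C[Si](C)(C)OC1=C(O[Si](C)(C)C(C)(C)C)[C@H](c2ccc(OCOC)cc2)O[C@@H](CCc2ccc(OCOC)cc2)C1 | intermediate
17 | (2S,3R,6S)-3-[(tert-butyldimethylsilyl)oxy]-2-[4-(methoxymethoxy)phenyl]-6-{2-[4-(methoxymethoxy)phenyl]ethyl}oxan-4-one | O=C1C[C@H](CCc2ccc(OCOC)cc2)O[C@@H](c2ccc(OCOC)cc2)[C@H]1O[Si](C)(C)C(C)(C)C | intermediate
18 | potassium enolate of 17 (C4–C5 enolate) | [K+].[O-]C1=C[C@H](CCc2ccc(OCOC)cc2)O[C@@H](c2ccc(OCOC)cc2)[C@H]1O[Si](C)(C)C(C)(C)C | intermediate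
19 | (2S,3R,6S)-3-[(tert-butyldimethylsilyl)oxy]-2-[4-(methoxymethoxy)phenyl]-6-{2-[4-(methoxymethoxy)phenyl]ethyl}-3,6-dihydro-2H-pyran-4-yl trifluoromethanesulfonate | O=S(=O)(OC1=C[C@H](CCc2ccc(OCOC)cc2)O[C@@H](c2ccc(OCOC)cc2)[C@H]1O[Si](C)(C)C(C)(C)C)C(F)(F)F | intermediate
20 | 5-methoxybenzene-1,3-diol | COc1cc(O)cc(O)c1 | starting material
21 | 1-methoxy-3,5-bis(methoxymethoxy)benzene | COCOc1cc(OC)cc(OCOC)c1 | intermediate
22 | [4-methoxy-2,6-bis(methoxymethoxy)phenyl]lithium | COCOc1cc(OC)cc(OCOC)c1[Li] | intermediate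
23 | [4-methoxy-2,6-bis(methoxymethoxy)phenyl]boronic acid | COCOc1cc(OC)cc(OCOC)c1B(O)O | intermediate
24 | tert-butyl{[(2S,3S,6S)-4-[4-methoxy-2,6-bis(methoxymethoxy)phenyl]-2-[4-(methoxymethoxy)phenyl]-6-{2-[4-(methoxymethoxy)phenyl]ethyl}-3,6-dihydro-2H-pyran-3-yl]oxy}dimethylsilane | COCOc1cc(OC)cc(OCOC)c1C1=C[C@H](CCc2ccc(OCOC)cc2)O[C@@H](c2ccc(OCOC)cc2)[C@H]1O[Si](C)(C)C(C)(C)C | intermediate
25 | (2S,3S,6S)-4-[4-methoxy-2,6-bis(methoxymethoxy)phenyl]-2-[4-(methoxymethoxy)phenyl]-6-{2-[4-(methoxymethoxy)phenyl]ethyl}-3,6-dihydro-2H-pyran-3-ol | COCOc1cc(OC)cc(OCOC)c1C1=C[C@H](CCc2ccc(OCOC)cc2)O[C@@H](c2ccc(OCOC)cc2)[C@H]1O | intermediate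
26 | (2S,3S,4S,6S)-4-[4-methoxy-2,6-bis(methoxymethoxy)phenyl]-2-[4-(methoxymethoxy)phenyl]-6-{2-[4-(methoxymethoxy)phenyl]ethyl}oxan-3-ol | COc1cc(OCOC)c([C@@H]2C[C@H](CCc3ccc(OCOC)cc3)O[C@@H](c3ccc(OCOC)cc3)[C@H]2O)c(OCOC)c1 | intermediate
27 | (2S,3S,4S,6S)-4-[3-bromo-4-methoxy-2,6-bis(methoxymethoxy)phenyl]-2-[4-(methoxymethoxy)phenyl]-6-{2-[4-(methoxymethoxy)phenyl]ethyl}oxan-3-ol | COc1cc(OCOC)c([C@@H]2C[C@H](CCc3ccc(OCOC)cc3)O[C@@H](c3ccc(OCOC)cc3)[C@H]2O)c(OCOC)c1Br | intermediate
28 | 4-hydroxybenzaldehyde | O=Cc1ccc(O)cc1 | starting material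
29 | 4-(methoxymethoxy)benzaldehyde | COCOc1ccc(C=O)cc1 | intermediate
30 | diethyl {2-[methoxy(methyl)amino]-2-oxoethyl}phosphonate | CCOP(=O)(CC(=O)N(C)OC)OCC | starting material
31 | (2E)-N-methoxy-3-[4-(methoxymethoxy)phenyl]-N-methylprop-2-enamide | COCOc1ccc(/C=C/C(=O)N(C)OC)cc1 | intermediate
32 | lithium alkoxide–aryllithium from 27 (C3–OLi; ring A C–Li in place of C–Br) | COc1cc(OCOC)c([C@@H]2C[C@H](CCc3ccc(OCOC)cc3)O[C@@H](c3ccc(OCOC)cc3)[C@H]2O[Li])c(OCOC)c1[Li] | intermediate
33 | (2E)-1-{3-[(2S,3S,4S,6S)-3-hydroxy-2-[4-(methoxymethoxy)phenyl]-6-{2-[4-(methoxymethoxy)phenyl]ethyl}oxan-4-yl]-6-methoxy-2,4-bis(methoxymethoxy)phenyl}-3-[4-(methoxymethoxy)phenyl]prop-2-en-1-one | COc1cc(OCOC)c([C@@H]2C[C@H](CCc3ccc(OCOC)cc3)O[C@@H](c3ccc(OCOC)cc3)[C@H]2O)c(OCOC)c1C(=O)/C=C/c1ccc(OCOC)cc1 | intermediate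
34 | hexakis(trimethylsilyl) ether of 35 (five aryl O–SiMe3 groups and C3–O–SiMe3) | COc1cc(O[Si](C)(C)C)c([C@@H]2C[C@H](CCc3ccc(O[Si](C)(C)C)cc3)O[C@@H](c3ccc(O[Si](C)(C)C)cc3)[C@H]2O[Si](C)(C)C)c(O[Si](C)(C)C)c1C(=O)/C=C/c1ccc(O[Si](C)(C)C)cc1 | intermediate
35 | (2E)-1-{2,4-dihydroxy-3-[(2S,3S,4S,6S)-3-hydroxy-2-(4-hydroxyphenyl)-6-[2-(4-hydroxyphenyl)ethyl]oxan-4-yl]-6-methoxyphenyl}-3-(4-hydroxyphenyl)prop-2-en-1-one | COc1cc(O)c([C@@H]2C[C@H](CCc3ccc(O)cc3)O[C@@H](c3ccc(O)cc3)[C@H]2O)c(O)c1C(=O)/C=C/c1ccc(O)cc1 | target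

## Step count and risks

Total steps: 19. Longest linear sequence: 12 steps (steps 3, 4, 5, 6, 8, 9, 12, 13, 14, 15, 18, 19, starting from 4).

The three steps most likely to fail:

**Step 6.** The aldol addition of the tetrasubstituted, doubly silylated diene may be slow on the titanium catalyst, facial discrimination of the unbranched aldehyde may be poor, or the enol silyl ether at C3 may be hydrolysed during ring closure. The fallback sets out from 3 and comes back at 11. The same (R)-BINOL/Ti(Oi-Pr)4 catalysis, followed by TFA, is run with commercial 1-methoxy-3-(trimethylsilyloxy)buta-1,3-diene, for which this catalysis is established, and should give (2S)-2-{2-[4-(methoxymethoxy)phenyl]ethyl}-2,3-dihydro-4H-pyran-4-one F1. The C3 oxygen is then introduced after ring formation: DMDO epoxidation of the enol-ether double bond and methanolysis should give (6S)-3-hydroxy-2-methoxy-6-{2-[4-(methoxymethoxy)phenyl]ethyl}oxan-4-one F2 (mixture at C2 and C3, both centres lost later). Silylation (TBSOTf, 2,6-lutidine, CH2Cl2) gives (6S)-3-[(tert-butyldimethylsilyl)oxy]-2-methoxy-6-{2-[4-(methoxymethoxy)phenyl]ethyl}oxan-4-one F3, and β-elimination of methanol with DBU in CH2Cl2 returns 11.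

**Step 8.** The α-silyloxy vinylogous ester may resist the cuprate (1,2-addition or recovered enone), or protonation at C3 may be unselective or followed by epimerisation through the enol. The fallback sets out from 11 and 13 and comes back at 17. Bromide 13 is converted (n-BuLi, THF, −78 °C; B(Oi-Pr)3; aq. NH4Cl) into [4-(methoxymethoxy)phenyl]boronic acid F4, which is added to 11 by rhodium-catalysed conjugate addition ([Rh(cod)(OH)]2, 3 mol %, dioxane/H2O, 50 °C). Arylrhodation should again occur anti to the C6 chain, and the rhodium enolate is hydrolysed by water under near-neutral conditions to give 17.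

**Step 14.** The alkene is shielded on both faces by the ortho substituents of ring A, so the cationic iridium catalyst may fail to bind it or may be deactivated before conversion is complete. The fallback sets out from 25 and comes back at 26. It is a hydrogen-atom-transfer hydrogenation (Mn(dpm)3 cat., PhSiH3, t-BuOOH, i-PrOH, rt), a radical process that needs no alkene coordination. The hydrogen atom adds to C5, and the tertiary C4 radical should be reduced from the less hindered face. In the conformer with pseudoaxial C3 hydroxyl and pseudoaxial C6 chain this is the face syn to the hydroxyl, the same outcome as the directed reaction; the facial preference here rests on conformational bias, not on coordination, so it is less secure. No new compound arises (F0).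

## Further compounds

F1 | step 6 | (2S)-2-{2-[4-(methoxymethoxy)phenyl]ethyl}-2,3-dihydro-4H-pyran-4-one | O=C1C[C@H](CCc2ccc(OCOC)cc2)OC=C1
F2 | step 6 | (6S)-3-hydroxy-2-methoxy-6-{2-[4-(methoxymethoxy)phenyl]ethyl}oxan-4-one (mixture at C2 and C3) | O=C1C[C@H](CCc2ccc(OCOC)cc2)OC(OC)C1O
F3 | step 6 | (6S)-3-[(tert-butyldimethylsilyl)oxy]-2-methoxy-6-{2-[4-(methoxymethoxy)phenyl]ethyl}oxan-4-one (mixture at C2 and C3) | O=C1C[C@H](CCc2ccc(OCOC)cc2)OC(OC)C1O[Si](C)(C)C(C)(C)C
F4 | step 8 | [4-(methoxymethoxy)phenyl]boronic acid | COCOc1ccc(B(O)O)cc1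
F0 | step 14 | none | none
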